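Ring C is opened at C14–C15: the azonine is closed last by ring-closing metathesis between the vinyl group on quaternary C16 and an N-allyl carbamate at the end of the C9–C11 arm. That single operation forms the nine-membered ring and its last skeletal bond. It exploits the C8=C9 enone, exocyclic to ring B and cis within ring C, which turns C10, C11 and N12 back towards C16. Since this geometry places C10 next to the quaternary centre, it is fixed beforehand by face-selective diimide reduction of an exocyclic allene. The precursor 25 is the cis-fused hydrindenone diacetate bearing the C16 vinyl group and the alkylidene chain ending in N(allyl)Teoc.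

Key step: step 18

Locants: all intermediates keep the target's skeleton locants (C1–C11, N12, C13–C16; rings A, B, C). "Down" is the ring-A face that carries ring B (C6, C8); "up" is the face of C15 and H-5.
Assumption: the (S,S)-ligand in step 3 is taken to give the enantiomer drawn for 6; if the sense of induction is the opposite, the (R,R)-ligand is used.

Step 1
Reactants: 1 methyl 2-oxocyclopentane-1-carboxylate
Product: 3 methyl 5-oxocyclopent-1-ene-1-carboxylate, via α-phenylselanyl keto ester 2 (not isolated)
Conditions: PhSeCl, pyridine, CH2Cl2, 0 °C; then 30% H2O2, 0 °C → rt; used at once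
Reagents that add atoms: none
Why: α-Selenenylation of the β-keto ester followed by selenoxide syn-elimination should give the doubly activated cyclopentenone, the only β-hydrogens being those of the ring CH2.

Step 2
Reactants: 4 3-methylbut-2-enal
Product: 5 triethyl{[(1E)-3-methylbuta-1,3-dien-1-yl]oxy}silane
Conditions: Et3SiOTf, Et3N, Et2O, 0 °C → rt
Reagents that add atoms: triethylsilyl trifluoromethanesulfonate, CC[Si](CC)(CC)OS(=O)(=O)C(F)(F)F
Why: O-Silylation of the enal and γ-deprotonation (dienol silyl ether formation) should give mainly the E-configured 1-silyloxy diene, the only isomer that can reach the s-cis form needed in step 3.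

Step 3
Reactants: 3 methyl 5-oxocyclopent-1-ene-1-carboxylate; 5 triethyl{[(1E)-3-methylbuta-1,3-dien-1-yl]oxy}silane
Product: 6 methyl (3aR,7S,7aS)-5-methyl-1-oxo-7-(triethylsilyloxy)-1,2,3,3a,4,7-hexahydro-7aH-indene-7a-carboxylate (cis-fused; C1 silyloxy down, cis to C8; ester up)
Conditions: Cu(OTf)2 (10 mol %), (S,S)-t-Bu-box (11 mol %), 4 Å sieves, CH2Cl2, −78 → −40 °C
Reagents that add atoms: none
Why: Lewis-acid-catalysed Diels–Alder reaction in which the chelated β-keto ester adds with ortho/para regiochemistry (O-bearing C1 to C16, C4 to C5), suprafacial addition fixes the cis ring fusion, the endo position of the ring ketone puts the C1 oxygen cis to C8, and the bis(oxazoline) ligand on divalent copper selects the enantioface, so C1, C5 and C16 are set together.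

Step 4
Reactants: 6 Diels–Alder adduct
Product: 7 C7=C8 enol triflate of 6 (other centres unchanged)
Conditions: KN(SiMe3)2, PhNTf2, THF, −78 °C
Reagents that add atoms: N-phenylbis(trifluoromethanesulfonimide), O=S(=O)(N(c1ccccc1)S(=O)(=O)C(F)(F)F)C(F)(F)F
Why: Enolate O-sulfonylation, regiochemically unambiguous because the ketone can enolize only towards C7 (C16 is quaternary and the ester has no α-hydrogen).

Step 5
Reactants: 7 enol triflate; 8 prop-2-yn-1-ol
Product: 10 enyne diol (C1–OH, C2=C3, C7=C8, 3-hydroxyprop-1-ynyl on C8, ester on C16), via silyl-protected enyne 9 (not isolated)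
Conditions: Pd(PPh3)4 (5 mol %), CuI (10 mol %), Et3N, DMF, rt; then Bu4NF, THF, 0 °C
Reagents that add atoms: none
Why: Sonogashira coupling of a cyclopentenyl triflate flanked by a quaternary carbon (the situation of steroidal D-ring enol triflates) brings in C9–C11, and fluoride then cleaves the silyl ether to free the C1 hydroxyl that directs step 6.

Step 6
Reactants: 10 enyne diol
Product: 12 bis-epoxide (2,3-epoxide down, syn to C1–OH; 7,8-epoxide of either configuration), via ring-A epoxide 11 (not isolated)
Conditions: VO(acac)2 (5 mol %), t-BuOOH, CH2Cl2, 0 °C → rt; then m-CPBA, NaHCO3, 0 °C → rt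
Reagents that add atoms: tert-butyl hydroperoxide, CC(C)(C)OO; 3-chloroperoxybenzoic acid, OOC(=O)c1cccc(Cl)c1
Why: Vanadium-catalysed hydroxyl-directed epoxidation delivers oxygen to C2=C3 on the face of the C1 hydroxyl (this becomes the C3 configuration), and the peracid (Prilezhaev epoxidation) then oxidizes the remaining trisubstituted enyne alkene C7=C8, whose facial outcome is without consequence.

Step 7
Reactants: 12 bis-epoxide
Product: 13 allenol (C7 carbinol, exocyclic allene C8=C9=C10, C11–OH; ring-A epoxy alcohol and ester unchanged; C7 and the allene axis as mixtures)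
Conditions: Pd2(dba)3·CHCl3 (2.5 mol %), PBu3 (10 mol %), HCO2H, Et3N, THF, rt
Reagents that add atoms: none
Why: Palladium-catalysed SN2′ hydrogenolysis of a propargylic oxirane, in which zerovalent palladium opens the C8–O bond by attack at C10 and hydride from formate should give the α-allenic alcohol, the unactivated ring-A epoxide and the ester staying inert; the new C7 carbinol and the allene axis are uncontrolled and both are erased later.

Step 8
Reactants: 13 allenol
Product: 14 alkenyl triol (C7–OH, C8=C9 with C10 syn to C16 and anti to C7, C11–OH; ring-A epoxy alcohol and ester unchanged)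
Conditions: 2-nitrobenzenesulfonohydrazide, Et3N, CH2Cl2, rt
Reagents that add atoms: none
Why: Diimide syn transfer hydrogenation of an allene, in which the less substituted C9=C10 π bond lies in the plane of ring B and should be attacked from the side of the C7 carbinol CH and not from the side of fully substituted C16, so the new C9–H ends up syn to C7 and C10 syn to C16, the kinetically set geometry that ring C needs.

Step 9
Reactants: 14 alkenyl triol
Product: 15 tris(triethylsilyl) ether of 14 (O-1, O-7, O-11)
Conditions: Et3SiCl, imidazole, DMAP (cat.), DMF, rt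
Reagents that add atoms: chlorotriethylsilane, CC[Si](Cl)(CC)CC
Why: Silyl ether formation masks the three hydroxyls against the oxidation and the ylide of steps 11 and 12 and keeps the C1 oxygen from becoming an alkoxide next to a C16 carbonyl.

Step 10
Reactants: 15 tris-silyl ether
Product: 16 diol (C3 tertiary alcohol with CH3 up and OH down, C2 now CH2, C15 primary alcohol; silyl ethers kept)
Conditions: LiAlH4, THF, 0 °C → rt
Reagents that add atoms: none
Why: Hydride reduction turns the ester into the C15 alcohol and opens the trisubstituted oxirane by SN2 attack at the secondary C2 anti to the oxirane oxygen (assisted by delivery from the C15 alkoxyaluminate on that face), so the tertiary C3–O bond and the configuration set in step 6 are kept.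

Step 11
Reactants: 16 diol
Product: 17 C15 aldehyde of 16
Conditions: Dess–Martin periodinane, NaHCO3, CH2Cl2, rt
Reagents that add atoms: none
Why: Dess–Martin oxidation of the only oxidizable (primary, neopentyl) alcohol, the tertiary C3 hydroxyl being inert and the aldehyde having no α-hydrogen.

Step 12
Reactants: 17 aldehyde
Product: 18 C16 vinyl compound (C15=CH2; C3–OH free; three silyl ethers)
Conditions: Ph3PCH3Br, KN(SiMe3)2, THF, 0 °C; then 17, −78 °C → rt
Reagents that add atoms: methyltriphenylphosphonium bromide, C[P+](c1ccccc1)(c1ccccc1)c1ccccc1.[Br-]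
Why: Wittig methylenation of a non-enolizable aldehyde with the small unstabilized ylide, an extra equivalent of which takes up the tertiary hydroxyl.

Step 13
Reactants: 18 vinyl compound
Product: 19 tetraol (C1, C3, C7, C11 hydroxyls; C16 vinyl; C8=C9 alkene)
Conditions: Bu4NF, THF, rt
Reagents that add atoms: none
Why: Fluoride-induced desilylation of the three triethylsilyl ethers, with no carbonyl left on C16 that a transient C1 alkoxide could fragment.

Step 14
Reactants: 19 tetraol; 20 prop-2-en-1-amine (allylamine)
Product: 22 N-allyl secondary amine triol (N12 on C11), via C11 mesylate 21 (not isolated)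
Conditions: MsCl (1.05 equiv), 2,4,6-collidine, CH2Cl2, −30 °C; then 20 (excess), 40 °C
Reagents that add atoms: none
Why: Selective sulfonylation of the single primary alcohol with a hindered base at low temperature, followed by SN2 displacement with excess primary amine, should leave the secondary and tertiary hydroxyls untouched.

Step 15
Reactants: 22 secondary amine
Product: 23 N-allyl N-[2-(trimethylsilyl)ethoxycarbonyl] carbamate triol
Conditions: Teoc-OSu, Et3N, CH2Cl2, rt
Reagents that add atoms: 2-(trimethylsilyl)ethyl N-succinimidyl carbonate, C[Si](C)(C)CCOC(=O)ON1C(=O)CCC1=O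
Why: Carbamate formation by N-acylation of the amine with an active carbonate, which the hindered secondary and tertiary hydroxyls do not attack.

Step 16
Reactants: 23 carbamate triol
Product: 24 enone diol (C7 ketone conjugated with C8=C9; C1 and C3 hydroxyls free)
Conditions: MnO2, CH2Cl2, rt
Reagents that add atoms: none
Why: MnO2 oxidation is selective for the allylic C7 alcohol over the saturated C1 and tertiary C3 hydroxyls and does not touch the alkene geometry.

Step 17
Reactants: 24 enone diol
Product: 25 metathesis precursor (1,3-diacetate; C7 ketone; C8=C9 with C10 syn to C16; N(allyl)Teoc on C11; C16 vinyl)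
Conditions: Ac2O, DMAP, Et3N, CH2Cl2, rt → 40 °C
Reagents that add atoms: acetic anhydride, CC(=O)OC(C)=O
Why: DMAP-catalysed acylation esterifies the hindered secondary C1 and the tertiary C3 hydroxyl, and is placed last so that the acetates meet no hydride, ylide, fluoride or amine.

Step 18
Reactants: 25 metathesis precursor
Product: 26 N-Teoc 14,15-dehydro azonine (ring C closed, C14=C15 cis)
Conditions: second-generation Grubbs catalyst (H2IMes)(PCy3)Cl2Ru=CHPh (10 mol %, in portions), toluene (1 mM), 80 °C, argon sparge
Reagents that add atoms: none
Why: The ruthenium benzylidene exchanges onto the unhindered N-allyl terminus, the new alkylidene adds [2+2] to the neopentyl C16 vinyl group, and the ruthenacyclobutane cycloreverts to the C14=C15 alkene and a ruthenium methylidene that carries the chain with loss of ethylene. The closest known reaction type is ring-closing olefin metathesis of N-allyl carbamates to medium-ring unsaturated azacycles with second-generation ruthenium carbenes. Ring C closes end to end by joining the two terminal alkene carbons C14 and C15 into an endocyclic alkene of the nine-membered ring; no other ring forms. No stereocentre is created, and the geometry of the new alkene (expected cis for ring strain) does not matter because step 19 removes it. The step needs cyclization to beat oligomerization and needs the enone alkene to stay out of the metathesis. High dilution, the turn imposed by C10 lying syn to C16 across C8=C9 together with the planar carbamate, and the inertness of a trisubstituted electron-poor alkene towards the catalyst should secure both.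

Step 19
Reactants: 26 dehydro azonine
Product: 27 N-Teoc azonane (C14–C15 saturated)
Conditions: 2-nitrobenzenesulfonohydrazide, Et3N, CH2Cl2, rt
Reagents that add atoms: none
Why: Diimide reduction by concerted syn hydrogen transfer should take the isolated cis-disubstituted C14=C15 alkene and leave the trisubstituted, conjugated C8=C9 bond, the ketone and the acetates alone.

Step 20
Reactants: 27 N-Teoc azonane
Product: 28 target CNP0120442.1
Conditions: Bu4NF, THF, 0 °C → rt
Reagents that add atoms: none
Why: Fluoride attack on silicon triggers β-elimination and decarboxylation of the silylethyl carbamate to free N12, under conditions the two acetates and the enone should tolerate.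

Compound list
1 | methyl 2-oxocyclopentane-1-carboxylate | COC(=O)C1CCCC1=O | starting material
2 | methyl 2-oxo-1-(phenylselanyl)cyclopentane-1-carboxylate (racemic) | COC(=O)C1([Se]c2ccccc2)CCCC1=O | intermediate
3 | methyl 5-oxocyclopent-1-ene-1-carboxylate | COC(=O)C1=CCCC1=O | intermediate
4 | 3-methylbut-2-enal | CC(C)=CC=O | starting material
5 | triethyl{[(1E)-3-methylbuta-1,3-dien-1-yl]oxy}silane | C=C(C)/C=C/O[Si](CC)(CC)CC | intermediate
6 | methyl (3aR,7S,7aS)-5-methyl-1-oxo-7-(triethylsilyloxy)-1,2,3,3a,4,7-hexahydro-7aH-indene-7a-carboxylate | CC[Si](CC)(CC)O[C@H]1C=C(C)C[C@H]2CCC(=O)[C@]21C(=O)OC | intermediate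
7 | C7=C8 enol triflate of 6 | CC[Si](CC)(CC)O[C@H]1C=C(C)C[C@H]2CC=C(OS(=O)(=O)C(F)(F)F)[C@]21C(=O)OC | intermediate
8 | prop-2-yn-1-ol | C#CCO | starting material
9 | C1 triethylsilyl ether of enyne diol 10 | CC[Si](CC)(CC)O[C@H]1C=C(C)C[C@H]2CC=C(C#CCO)[C@]21C(=O)OC | intermediate
10 | enyne diol (C1–OH, 3-hydroxyprop-1-ynyl on C8) | O[C@H]1C=C(C)C[C@H]2CC=C(C#CCO)[C@]21C(=O)OC | intermediate
11 | 2,3-epoxide of 10, oxirane syn to C1–OH | O[C@H]1[C@H]3O[C@@]3(C)C[C@H]2CC=C(C#CCO)[C@]21C(=O)OC | intermediate
12 | 2,3:7,8-bis-epoxide (C7/C8 configuration not controlled) | O[C@H]1[C@H]3O[C@@]3(C)C[C@H]2CC4OC4(C#CCO)[C@]21C(=O)OC | intermediate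
13 | allenol with C7–OH, C8=C9=C10 and C11–OH (C7 and axis as mixtures) | O[C@H]1[C@H]3O[C@@]3(C)C[C@H]2CC(O)C(=C=CCO)[C@]21C(=O)OC | intermediate
14 | alkenyl triol, C10 syn to C16 across C8=C9 | O[C@H]1[C@H]3O[C@@]3(C)C[C@H]2CC(O)/C(=C/CCO)[C@]21C(=O)OC | intermediate
15 | tris(triethylsilyl) ether of 14 | CC[Si](CC)(CC)O[C@H]1[C@H]3O[C@@]3(C)C[C@H]2CC(O[Si](CC)(CC)CC)/C(=C/CCO[Si](CC)(CC)CC)[C@]21C(=O)OC | intermediate
16 | C3 tertiary alcohol / C15 primary alcohol, silyl ethers kept | CC[Si](CC)(CC)O[C@H]1C[C@@](C)(O)C[C@H]2CC(O[Si](CC)(CC)CC)/C(=C/CCO[Si](CC)(CC)CC)[C@]21CO | intermediate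
17 | C15 aldehyde of 16 | CC[Si](CC)(CC)O[C@H]1C[C@@](C)(O)C[C@H]2CC(O[Si](CC)(CC)CC)/C(=C/CCO[Si](CC)(CC)CC)[C@]21C=O | intermediate
18 | C16 vinyl compound, C3–OH free, three silyl ethers | CC[Si](CC)(CC)O[C@H]1C[C@@](C)(O)C[C@H]2CC(O[Si](CC)(CC)CC)/C(=C/CCO[Si](CC)(CC)CC)[C@]21C=C | intermediate
19 | tetraol with C16 vinyl | O[C@H]1C[C@@](C)(O)C[C@H]2CC(O)/C(=C/CCO)[C@]21C=C | intermediate
20 | prop-2-en-1-amine (allylamine) | C=CCN | starting material
21 | C11 methanesulfonate of 19 | O[C@H]1C[C@@](C)(O)C[C@H]2CC(O)/C(=C/CCOS(C)(=O)=O)[C@]21C=C | intermediate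
22 | N-allyl secondary amine triol | O[C@H]1C[C@@](C)(O)C[C@H]2CC(O)/C(=C/CCNCC=C)[C@]21C=C | intermediate
23 | N-allyl N-Teoc carbamate triol | O[C@H]1C[C@@](C)(O)C[C@H]2CC(O)/C(=C/CCN(CC=C)C(=O)OCC[Si](C)(C)C)[C@]21C=C | intermediate
24 | enone diol | O[C@H]1C[C@@](C)(O)C[C@H]2CC(=O)/C(=C/CCN(CC=C)C(=O)OCC[Si](C)(C)C)[C@]21C=C | intermediate
25 | metathesis precursor: hydrindenone 1,3-diacetate with C16 vinyl and N-allyl carbamate | CC(=O)O[C@H]1C[C@@](C)(OC(C)=O)C[C@H]2CC(=O)/C(=C/CCN(CC=C)C(=O)OCC[Si](C)(C)C)[C@]21C=C | intermediate
26 | N-Teoc 14,15-dehydro derivative of the target | CC(=O)O[C@H]1C[C@@](C)(OC(C)=O)C[C@H]2CC(=O)/C3=C/CCN(C(=O)OCC[Si](C)(C)C)C/C=C\[C@@]321 | intermediate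
27 | N-Teoc derivative of the target | CC(=O)O[C@H]1C[C@@](C)(OC(C)=O)C[C@H]2CC(=O)/C3=C/CCN(C(=O)OCC[Si](C)(C)C)CCC[C@@]321 | intermediate
28 | CNP0120442.1 | CC(=O)O[C@H]1C[C@@](C)(OC(C)=O)C[C@H]2CC(=O)/C3=C/CCNCCC[C@@]321 | target

Total: 20 steps. Longest linear sequence: 19 steps (steps 1 and 3–20 from 1; step 2 makes the diene in a one-step side branch).

Steps most likely to fail

Step 18. Closure of the strained nine-membered ring may be outrun by intermolecular metathesis through the N-allyl termini, because the neopentyl vinyl group, crowded by the neighbouring C1 acetate, engages the ruthenium alkylidene slowly. The fallback inverts ring closure and acylation. It sets out from enone diol 24, which is cyclized with the same ruthenium carbene at high dilution; the free C1 hydroxyl, homoallylic to the vinyl group, is smaller than the acetate and can hydrogen-bond to a chloride ligand of the carbene. This gives the ring-closed diol F1, which is acetylated (Ac2O, DMAP, Et3N) and so returns to the route at 26.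

Step 3. The uncatalysed background cycloaddition of the very reactive dienophile, or partial desilylation of the diene by the Lewis acid, may erode enantioface control. The fallback gives up asymmetric catalysis. It sets out from 3 and 5, runs the cycloaddition without chiral ligand (thermal or with ZnCl2) to racemic material, that is 6 together with the enantiomer of 6 F2, and resolves it by preparative chromatography on a chiral stationary phase. It returns to the route at 6.

Step 10. Hydride opening of the hindered trisubstituted oxirane may be slow or misdirected: attack at the tertiary C3, or capture of C2 by the C15 alkoxide once the ester has been reduced. The fallback separates the two reductions and uses a soft nucleophile. It sets out from 15: phenylselenide (PhSeSePh, NaBH4, EtOH) opens the oxirane at C2 while the ester is still intact, giving the hydroxy selenide F3; radical deselenation (Bu3SnH, AIBN, toluene, 80 °C) gives the hydroxy ester F4; LiAlH4 then reduces only the ester. It returns to the route at 16.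

Further compounds
F1 | step 18 | ring-closed diol: N-Teoc 14,15-dehydro azonine with free C1 and C3 hydroxyls | O[C@H]1C[C@@](C)(O)C[C@H]2CC(=O)/C3=C/CCN(C(=O)OCC[Si](C)(C)C)C/C=C\[C@@]321
F2 | step 3 | enantiomer of 6 | CC[Si](CC)(CC)O[C@@H]1C=C(C)C[C@@H]2CCC(=O)[C@@]21C(=O)OC
F3 | step 10 | hydroxy selenide: C2 phenylselanyl (up), C3 tertiary alcohol, ester and silyl ethers intact | CC[Si](CC)(CC)O[C@H]1[C@H]([Se]c3ccccc3)[C@@](C)(O)C[C@H]2CC(O[Si](CC)(CC)CC)/C(=C/CCO[Si](CC)(CC)CC)[C@]21C(=O)OC
F4 | step 10 | hydroxy ester: C3 tertiary alcohol, C2 CH2, ester and silyl ethers intact | CC[Si](CC)(CC)O[C@H]1C[C@@](C)(O)C[C@H]2CC(O[Si](CC)(CC)CC)/C(=C/CCO[Si](CC)(CC)CC)[C@]21C(=O)OC
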